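The closed vessel is charged with a racemate, so left-handed substrate makes up 50.0% of the substrates together, and that share is the ceiling for left-handed product.

common to all: left-handed substrate 0.11 M; right-handed substrate 0.11 M; precatalyst 2.9 mM

|  | reagent | temperature | remark | time |
|---|---|---|---|---|
| gamma | 0.17 M | 55 °C | run made earlier |  |
| epsilon | 0.66 M | 88 °C | run made earlier |  |
| maple | 0.330 M | 80 °C |  | 10 d |
| ash | 0.330 M | 60 °C |  | 10 d |
| larch | 0.330 M | 100 °C |  | 10 d |
| birch | 0.330 M | 40 °C |  | 10 d |

| run | time / d | left-handed product / % | left-handed substrate / % |
|---|---|---|---|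
| gamma | 8.00 | 1 | 51 |
| gamma | 15.0 | 0 | 51 |
| gamma | 20.0 | 0 | 50 |
| gamma | 30.0 | 0 | 50 |
| gamma | 40.0 | 5 | 47 |
| epsilon | 1.04 | 2 | 47 |
| epsilon | 1.67 | 7 | 49 |
| epsilon | 2.50 | 7 | 41 |
| epsilon | 4.00 | 17 | 33 |
| epsilon | 8.00 | 27 | 17 |
| epsilon | 12.0 | 36 | 13 |

(standard deviation of a reading: 1.5 percentage points)

- the best flask by amount of left-handed product, in percent of the left-handed substrate and right-handed substrate together charged; "all alike" if 1.5 percentage points covers them all (maple / ash / larch / birch / all alike)
- amount of left-handed product at the end, in percent of the left-handed substrate and right-handed substrate together charged, maple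
- amount of left-handed product at the end, in percent of the left-handed substrate and right-handed substrate together charged, ash
- amount of left-handed product at the end, in percent of the left-handed substrate and right-handed substrate together charged, larch
- amount of left-handed product at the end, in percent of the left-handed substrate and right-handed substrate together charged, birch

- free catalyst is single-handed; left-handed substrate and right-handed substrate are mirror images of each other, charged as a racemate, each of them at the stated concentration

In the epsilon run left-handed product and left-handed substrate together stay near that ceiling, with readings at 12.0 d that add to 49.0%. The open matter is how fast the ceiling is approached. Between 2.50 d and 12.0 d the readings of left-handed substrate fall from 41% to 13%, which gives as a reading the epsilon pace 0.121 d⁻¹, the logarithmic fall of left-handed substrate per day, a pseudo-first-order constant.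

Reagent is the first setting. Larch holds half the epsilon reagent, still 1.50 times the substrates together. This reckoning assumes the pace follows reagent in proportion, so the reagent of larch is reckoned, at the epsilon temperature, to give a pace of 0.0605 d⁻¹.

Temperature is the second. The gamma run holds a quarter of the epsilon reagent, which at the epsilon temperature is reckoned to give 0.0311 d⁻¹, but at 55 °C its last reading of 47% gives about 0.00155 d⁻¹, far slower. Under that assumption heat counts heavily between 55 °C and 88 °C, so the four flasks, which share reagent and time, are ranked by temperature as larch, maple, ash, birch, with ash and birch reckoned near the reading of 1% that the gamma run gives at 8.00 d. Neither earlier run stands as hot as larch, so this reckoning gives larch no credit for its extra heat.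

Time is the third. Over 10 d the pace 0.0605 d⁻¹ is reckoned to bring larch to 22.7% of left-handed product.

The forecast names larch as best, with 18% in maple, 1% in ash, 0% in birch and 38% in larch, higher than the figure reckoned here, and adds “Catalyst decay at 100 °C is untested”.

Larch gives 17.3%, the most of the flasks, with maple at 14.1%, ash at 1.17% and birch at 0.0138%.

    reagent + catalyst intermediate B → free catalyst + right-handed product (k = 2.20 M⁻¹ h⁻¹, Ea = 83.0 kJ mol⁻¹)
    free catalyst + left-handed substrate ⇌ catalyst intermediate A (K = 5.30 M⁻¹, k = 230 M⁻¹ h⁻¹, Ea = 65.0 kJ mol⁻¹, ΔH = −30.0 kJ mol⁻¹)
    precatalyst ⇌ free catalyst (K = 0.120, k = 0.0310 h⁻¹, Ea = 130 kJ mol⁻¹, ΔH = −53.0 kJ mol⁻¹)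
    free catalyst + right-handed substrate ⇌ catalyst intermediate B (K = 180 M⁻¹, k = 230 M⁻¹ h⁻¹, Ea = 58.0 kJ mol⁻¹, ΔH = −23.0 kJ mol⁻¹)
    reagent + catalyst intermediate A → free catalyst + left-handed product (k = 5.50 M⁻¹ h⁻¹, Ea = 79.0 kJ mol⁻¹)
    (constants at 80 °C)

At the end larch holds 94.5% of its catalyst as precatalyst, more than the 80.2% in maple. With 65% of its left-handed substrate remaining, larch ran on average at 0.0426 d⁻¹, slower than the scaled pace. For the neighbour of larch with a quarter of its reagent, the epsilon pace scaled by reagent is 0.0152 d⁻¹, which reckons to 7.05%, and that neighbour holds 2.73% of left-handed product.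

(Readings and results were generated by integration for substances that don't exist; the scatter is artificial.)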